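## Retrosynthetic overview

- Locants: ring A = C4a, C5 (H), C6 (CO2Me), C7 (OMe), C8 (OH), C8a; ring B = C8a–C1(H)(CH3)–C2–C3–C4–C4a; the side chain C11 (CHCH3) to C16 (CH2OH) hangs on C4.
- Feature: C8a lies ortho to the C8 hydroxyl and is bridged to C4a by C1–C2–C3–C4, so a formyl carbon on C8a (C1) and a vinyl group on C4 (C3=C2) are the two ends of ring B. The C8 hydroxyl first steers formylation to C8a and then, through its hydrogen bond to the C1 carbonyl, points the formyl C–H at the vinyl group.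
- Disconnections, backwards: C1–CH3 and C1–H (enol triflate methylation, iridium hydrogenation) to the C1 ketone; C1–C2 by rhodium hydroacylation, which closes ring B, the only ring made (ring A is bought as methyl 2,3-dihydroxybenzoate); C8a–CHO by magnesium-mediated ortho-formylation; C3=C2 by methylenation; C4–C4a by copper/amine α-arylation of a citronellal-derived aldehyde with an aryl(mesityl)iodonium salt.
- Stereocentres: C11 from (S)-citronellal, C15 by Ru–BINAP hydrogenation, C4 by the amine catalyst, C1 by the iridium catalyst.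

Key step: step 14

Assumption: the antipodes written for the chiral catalysts of steps 7 and 10 follow the accepted models for the parent substrates; the face of attack that is required is stated in each step, and the mirror-image catalyst is taken if a model does not transfer.

Abbreviations: TBDPS = tert-butyldiphenylsilyl; MOM = methoxymethyl; NaBArF4 = Na[B(3,5-(CF3)2C6H3)4]; mesityl = 2,4,6-trimethylphenyl.

## Route

Step 1
Reactants: 1 methyl 2,3-dihydroxybenzoate
Product: 2 methyl 3-(benzyloxy)-2-hydroxybenzoate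
Conditions: BnBr (1.0 equiv), K2CO3 (1.1 equiv), acetone, rt
Reagents that add atoms: benzyl bromide, BrCc1ccccc1
Why: Williamson etherification; the 2-hydroxyl is locked in a hydrogen bond to the ester carbonyl and flanked on both sides, so one equivalent of benzyl bromide should go to the 3-hydroxyl.

Step 2
Reactants: 2 methyl 3-(benzyloxy)-2-hydroxybenzoate
Product: 3 methyl 3-(benzyloxy)-2-hydroxy-5-iodobenzoate
Conditions: NIS, CF3CO2H (cat.), MeCN, rt
Reagents that add atoms: N-iodosuccinimide, O=C1CCC(=O)N1I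
Why: Electrophilic aromatic iodination, which should enter para to the free phenol and meta to the ester (C5 of the benzoate), the position at which 3-alkoxysalicylates are halogenated.

Step 3
Reactants: 3 methyl 3-(benzyloxy)-2-hydroxy-5-iodobenzoate
Product: 4 methyl 3-(benzyloxy)-5-iodo-2-methoxybenzoate
Conditions: MeI, K2CO3, DMF, 40 °C
Reagents that add atoms: iodomethane, CI
Why: O-Methylation of the salicylate hydroxyl (Williamson); the neighbouring oxygen carries an ether and not an acyl or silyl group, so no migration can blur the OMe/OBn pattern.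

Step 4
Reactants: 4 methyl 3-(benzyloxy)-5-iodo-2-methoxybenzoate
Product: 7 [3-(benzyloxy)-4-methoxy-5-(methoxycarbonyl)phenyl](mesityl)iodonium triflate, via hydroxy(tosyloxy)iodoarene 5 (not isolated), via aryl(mesityl)iodonium tosylate 6 (not isolated)
Conditions: mCPBA, TsOH·H2O, mesitylene, CH2Cl2/CF3CH2OH (1:1), rt; then aq. NaOTf
Reagents that add atoms: mesitylene, Cc1cc(C)cc(C)c1; sodium triflate, [Na+].[O-]S(=O)(=O)C(F)(F)F
Why: One-pot diaryliodonium synthesis (oxidation of the aryl iodide by mCPBA/TsOH to the trivalent-iodine species 5, electrophilic substitution on mesitylene to 6, anion metathesis); the ester keeps the iodoarene from over-oxidation, TsOH spares the benzyl ether, and the mesityl group later serves as the ligand that is not transferred.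

Step 5
Reactants: 8 (S)-citronellal
Product: 9 2-[(2S)-2,6-dimethylhept-5-en-1-yl]-1,3-dioxolane
Conditions: HOCH2CH2OH, pyridinium tosylate (cat.), cyclohexane, reflux (Dean–Stark)
Reagents that add atoms: ethane-1,2-diol, OCCO
Why: Acid-catalysed acetalisation with azeotropic removal of water masks the aldehyde for steps 6 to 8; the weak acid is chosen so that the ene cyclisation of citronellal to isopulegol does not compete, and C11 is not touched.

Step 6
Reactants: 9 2-[(2S)-2,6-dimethylhept-5-en-1-yl]-1,3-dioxolane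
Product: 10 (2E,6S)-7-(1,3-dioxolan-2-yl)-2,6-dimethylhept-2-en-1-ol
Conditions: SeO2 (cat.), t-BuOOH, CH2Cl2, rt, stopped at partial conversion
Reagents that add atoms: tert-butyl hydroperoxide, CC(C)(C)OO
Why: Catalytic SeO2 allylic oxidation (ene reaction then 2,3-sigmatropic shift) attacks the (E)-methyl group of the trisubstituted alkene and leaves the acetal alone.

Step 7
Reactants: 10 (2E,6S)-7-(1,3-dioxolan-2-yl)-2,6-dimethylhept-2-en-1-ol
Product: 11 (2S,6S)-7-(1,3-dioxolan-2-yl)-2,6-dimethylheptan-1-ol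
Conditions: H2 (100 atm), Ru(OAc)2[(S)-BINAP] (1 mol%), MeOH, rt
Reagents that add atoms: none
Why: Noyori hydroxyl-directed hydrogenation of an allylic alcohol; by analogy with geraniol, the (S)-BINAP complex should deliver hydrogen to the Re face of C15, which sets (15S), and the acetal and C11 are inert.

Step 8
Reactants: 11 (2S,6S)-7-(1,3-dioxolan-2-yl)-2,6-dimethylheptan-1-ol
Product: 12 tert-butyl{[(2S,6S)-7-(1,3-dioxolan-2-yl)-2,6-dimethylheptyl]oxy}diphenylsilane
Conditions: TBDPSCl, imidazole, DMF, rt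
Reagents that add atoms: tert-butyl(chloro)diphenylsilane, CC(C)(C)[Si](Cl)(c1ccccc1)c1ccccc1
Why: Silylation of the primary alcohol; the TBDPS ether is chosen because it should survive the aqueous acid of step 9 and BCl3 in step 12.

Step 9
Reactants: 12 tert-butyl{[(2S,6S)-7-(1,3-dioxolan-2-yl)-2,6-dimethylheptyl]oxy}diphenylsilane
Product: 13 (3S,7S)-3,7-dimethyl-8-(TBDPS-oxy)octanal
Conditions: 1 M HCl (aq), THF, rt
Reagents that add atoms: water, O
Why: Acid hydrolysis of the dioxolane, to which the TBDPS ether is stable; the stereocentre of the aldehyde sits at its β-carbon (C11), so it cannot epimerise.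

Step 10
Reactants: 13 (3S,7S)-3,7-dimethyl-8-(TBDPS-oxy)octanal; 7 [3-(benzyloxy)-4-methoxy-5-(methoxycarbonyl)phenyl](mesityl)iodonium triflate
Product: 14 methyl 3-(benzyloxy)-2-methoxy-5-[(2S,3S,7S)-3,7-dimethyl-1-oxo-8-(TBDPS-oxy)octan-2-yl]benzoate
Conditions: CuBr (10 mol%), (2R,5R)-5-benzyl-2-tert-butyl-3-methylimidazolidin-4-one·Cl3CCO2H (10 mol%), NaHCO3, toluene/Et2O (2:1), 23 °C
Reagents that add atoms: none
Why: Copper/amine dual catalysis (MacMillan α-arylation of aldehydes): CuBr takes the unhindered aryl group from 7 (mesityl stays on iodine) and the aryl–copper electrophile is attacked by the E-enamine of 13, whose Si face is shielded by the benzyl group of the catalyst, so the aryl group enters on the Re face of C4 and sets (4S) beside the untouched C11; the aldehyde is filtered and used at once because C4 is epimerisable.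

Step 11
Reactants: 14 methyl 3-(benzyloxy)-2-methoxy-5-[(2S,3S,7S)-3,7-dimethyl-1-oxo-8-(TBDPS-oxy)octan-2-yl]benzoate
Product: 15 methyl 3-(benzyloxy)-2-methoxy-5-[(3S,4S,8S)-4,8-dimethyl-9-(TBDPS-oxy)non-1-en-3-yl]benzoate
Conditions: CH2I2, Zn, Ti(OiPr)4, THF, rt
Reagents that add atoms: diiodomethane, ICI
Why: Takai methylenation; the non-basic gem-dimetal reagent converts the aldehyde into the C3=C2 vinyl group without enolisation, so C4 is kept, and it does not touch the methyl ester.

Step 12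
Reactants: 15 methyl 3-(benzyloxy)-2-methoxy-5-[(3S,4S,8S)-4,8-dimethyl-9-(TBDPS-oxy)non-1-en-3-yl]benzoate
Product: 16 methyl 3-hydroxy-2-methoxy-5-[(3S,4S,8S)-4,8-dimethyl-9-(TBDPS-oxy)non-1-en-3-yl]benzoate
Conditions: BCl3 (2 equiv), C6HMe5 (3 equiv), CH2Cl2, −78 °C; MeOH quench
Reagents that add atoms: none
Why: Lewis-acid debenzylation of the aryl benzyl ether with pentamethylbenzene as a non-basic cation scavenger, at a temperature where the vinyl group, the methyl ester, the neighbouring methyl ether and the TBDPS ether should not react (hydrogenolysis is excluded by the vinyl group).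

Step 13
Reactants: 16 methyl 3-hydroxy-2-methoxy-5-[(3S,4S,8S)-4,8-dimethyl-9-(TBDPS-oxy)non-1-en-3-yl]benzoate
Product: 18 methyl 4-formyl-3-hydroxy-2-methoxy-5-[(3S,4S,8S)-4,8-dimethyl-9-(TBDPS-oxy)non-1-en-3-yl]benzoate, via ortho-hydroxymethyl phenol 17 (not isolated)
Conditions: MgCl2, Et3N, (CH2O)n, MeCN, reflux
Reagents that add atoms: formaldehyde (from paraformaldehyde), C=O
Why: Magnesium-mediated ortho-formylation (Casnati–Skattebøl): the magnesium phenoxide delivers formaldehyde to the only free ortho carbon, C8a, to give 17, which a second formaldehyde oxidises by hydride transfer to the aldehyde; the chelate rules out attack at the para carbon C5.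

Step 14
Reactants: 18 methyl 4-formyl-3-hydroxy-2-methoxy-5-[(3S,4S,8S)-4,8-dimethyl-9-(TBDPS-oxy)non-1-en-3-yl]benzoate
Product: 19 methyl (8S)-4-hydroxy-3-methoxy-8-[(2S,6S)-6-methyl-7-(TBDPS-oxy)heptan-2-yl]-5-oxo-5,6,7,8-tetrahydronaphthalene-2-carboxylate
Conditions: [Rh(cod)Cl]2 (2.5 mol%), (R)-DTBM-SEGPHOS (5.5 mol%), NaBArF4 (6 mol%), ClCH2CH2Cl, 60 °C, no base
Reagents that add atoms: none
Why: Cationic monovalent rhodium (chloride removed by NaBArF4) binds the C3=C2 vinyl group and inserts into the formyl C–H bond to give an acyl hydride of trivalent rhodium; the hydride adds to C3, placing rhodium on the terminal carbon C2, and C–C reductive elimination from the seven-membered acyl–alkyl rhodacycle forms C1–C2. The closest known reaction is the endo-selective rhodium-catalysed hydroacylation of ortho-allylbenzaldehydes to 3,4-dihydronaphthalen-1(2H)-ones with this catalyst system. Ring B closes in the 6-endo mode and no stereocentre is created, so the ligand antipode bears on rate only, and C4 is kept as long as the alkene does not migrate. The step needs linear over branched insertion (the branched alkyl would close exo to a 2-methylindan-1-one) and no β-hydride elimination toward C4; the branched, aryl-bearing C4 next to the alkene crowds a rhodium–C3 bond, and the bulky bisphosphine is the ligand type that suppresses chain-walking in the parent series. The C8 hydroxyl is kept un-ionised: its hydrogen bond to the carbonyl oxygen holds the formyl C–H on the C4a side, aimed at the vinyl group, whereas a rhodium phenoxide chelate would hold the metal on the C8 side, out of reach of the alkene, and is therefore not wanted. The vinyl group fills the free site on rhodium, which together with the doubly ortho-substituted acyl group should slow decarbonylation.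

Step 15
Reactants: 19 methyl (8S)-4-hydroxy-3-methoxy-8-[(2S,6S)-6-methyl-7-(TBDPS-oxy)heptan-2-yl]-5-oxo-5,6,7,8-tetrahydronaphthalene-2-carboxylate
Product: 20 methyl (8S)-3-methoxy-4-(methoxymethoxy)-8-[(2S,6S)-6-methyl-7-(TBDPS-oxy)heptan-2-yl]-5-oxo-5,6,7,8-tetrahydronaphthalene-2-carboxylate
Conditions: MOMCl, i-Pr2NEt, CH2Cl2, 0 °C to reflux
Reagents that add atoms: chloromethyl methyl ether, COCCl
Why: Etherification of the hydrogen-bonded phenol, needed because a free phenol would be triflated in step 16; the MOM group leaves together with the silyl group in step 19.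

Step 16
Reactants: 20 methyl (8S)-3-methoxy-4-(methoxymethoxy)-8-[(2S,6S)-6-methyl-7-(TBDPS-oxy)heptan-2-yl]-5-oxo-5,6,7,8-tetrahydronaphthalene-2-carboxylate
Product: 22 methyl (8S)-3-methoxy-4-(methoxymethoxy)-8-[(2S,6S)-6-methyl-7-(TBDPS-oxy)heptan-2-yl]-5-(triflyloxy)-7,8-dihydronaphthalene-2-carboxylate, via potassium enolate 21 (not isolated)
Conditions: KN(SiMe3)2, THF, −78 °C; PhNTf2
Reagents that add atoms: N-phenylbis(trifluoromethanesulfonimide), O=S(=O)(N(c1ccccc1)S(=O)(=O)C(F)(F)F)C(F)(F)F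
Why: Kinetic deprotonation at C2 (the aryl ester has no α-hydrogen) and O-triflation of enolate 21 give the C1 enol triflate.

Step 17
Reactants: 22 methyl (8S)-3-methoxy-4-(methoxymethoxy)-8-[(2S,6S)-6-methyl-7-(TBDPS-oxy)heptan-2-yl]-5-(triflyloxy)-7,8-dihydronaphthalene-2-carboxylate
Product: 23 methyl (8S)-3-methoxy-4-(methoxymethoxy)-5-methyl-8-[(2S,6S)-6-methyl-7-(TBDPS-oxy)heptan-2-yl]-7,8-dihydronaphthalene-2-carboxylate
Conditions: MeZnCl, Pd(PPh3)4 (5 mol%), THF, 50 °C
Reagents that add atoms: methylzinc chloride, C[Zn]Cl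
Why: Negishi coupling of the enol triflate (oxidative addition to zerovalent palladium, transmetalation from zinc, reductive elimination) installs the C1 methyl group; unlike a methyl Grignard addition to the ketone, the organozinc does not touch the methyl ester.

Step 18
Reactants: 23 methyl (8S)-3-methoxy-4-(methoxymethoxy)-5-methyl-8-[(2S,6S)-6-methyl-7-(TBDPS-oxy)heptan-2-yl]-7,8-dihydronaphthalene-2-carboxylate
Product: 24 methyl (5R,8S)-3-methoxy-4-(methoxymethoxy)-5-methyl-8-[(2S,6S)-6-methyl-7-(TBDPS-oxy)heptan-2-yl]-5,6,7,8-tetrahydronaphthalene-2-carboxylate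
Conditions: H2 (50 bar), [Ir(cod)(tBu-PHOX)]BArF4 (2 mol%), CH2Cl2, rt
Reagents that add atoms: none
Why: Iridium N,P-ligand (Pfaltz-type) hydrogenation of an unfunctionalised trisubstituted alkene under catalyst control; the ligand antipode is chosen to add hydrogen to the Si face of C1, the face on the side of the C4 chain, so that the C1 methyl ends trans to that chain, (1R), a relation that also lets both benzylic substituents lie pseudoaxial, clear of the peri groups; loss of MOM or silyl groups to acidic iridium hydrides would be harmless, since step 19 removes both.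

Step 19
Reactants: 24 methyl (5R,8S)-3-methoxy-4-(methoxymethoxy)-5-methyl-8-[(2S,6S)-6-methyl-7-(TBDPS-oxy)heptan-2-yl]-5,6,7,8-tetrahydronaphthalene-2-carboxylate
Product: 25 methyl (5R,8S)-4-hydroxy-8-[(2S,6S)-7-hydroxy-6-methylheptan-2-yl]-3-methoxy-5-methyl-5,6,7,8-tetrahydronaphthalene-2-carboxylate (the target)
Conditions: HCl (1.25 M in MeOH), 40 °C
Reagents that add atoms: none
Why: Acid-catalysed methanolysis removes the MOM acetal and the silyl ether in one operation; the methyl ester is degenerate toward methanol and no stereocentre is labile.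

## Compound list

1 | methyl 2,3-dihydroxybenzoate | COC(=O)c1cccc(O)c1O | starting material
2 | methyl 3-(benzyloxy)-2-hydroxybenzoate | COC(=O)c1cccc(OCc2ccccc2)c1O | intermediate
3 | methyl 3-(benzyloxy)-2-hydroxy-5-iodobenzoate | COC(=O)c1cc(I)cc(OCc2ccccc2)c1O | intermediate
4 | methyl 3-(benzyloxy)-5-iodo-2-methoxybenzoate | COC(=O)c1cc(I)cc(OCc2ccccc2)c1OC | intermediate
5 | methyl 3-(benzyloxy)-5-[hydroxy(tosyloxy)iodo]-2-methoxybenzoate (not isolated) | COC(=O)c1cc(I(O)OS(=O)(=O)c2ccc(C)cc2)cc(OCc2ccccc2)c1OC | intermediate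
6 | [3-(benzyloxy)-4-methoxy-5-(methoxycarbonyl)phenyl](mesityl)iodonium tosylate (not isolated) | COC(=O)c1cc([I+]c2c(C)cc(C)cc2C)cc(OCc2ccccc2)c1OC.Cc1ccc(S(=O)(=O)[O-])cc1 | intermediate
7 | [3-(benzyloxy)-4-methoxy-5-(methoxycarbonyl)phenyl](mesityl)iodonium triflate | COC(=O)c1cc([I+]c2c(C)cc(C)cc2C)cc(OCc2ccccc2)c1OC.[O-]S(=O)(=O)C(F)(F)F | intermediate
8 | (S)-citronellal, (3S)-3,7-dimethyloct-6-enal | O=CC[C@@H](C)CCC=C(C)C | starting material
9 | 2-[(2S)-2,6-dimethylhept-5-en-1-yl]-1,3-dioxolane | O1CCOC1C[C@@H](C)CCC=C(C)C | intermediate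
10 | (2E,6S)-7-(1,3-dioxolan-2-yl)-2,6-dimethylhept-2-en-1-ol | O1CCOC1C[C@@H](C)CC/C=C(\C)CO | intermediate
11 | (2S,6S)-7-(1,3-dioxolan-2-yl)-2,6-dimethylheptan-1-ol | O1CCOC1C[C@@H](C)CCC[C@H](C)CO | intermediate
12 | tert-butyl{[(2S,6S)-7-(1,3-dioxolan-2-yl)-2,6-dimethylheptyl]oxy}diphenylsilane | O1CCOC1C[C@@H](C)CCC[C@H](C)CO[Si](c1ccccc1)(c1ccccc1)C(C)(C)C | intermediate
13 | (3S,7S)-3,7-dimethyl-8-(TBDPS-oxy)octanal | O=CC[C@@H](C)CCC[C@H](C)CO[Si](c1ccccc1)(c1ccccc1)C(C)(C)C | intermediate
14 | methyl 3-(benzyloxy)-2-methoxy-5-[(2S,3S,7S)-3,7-dimethyl-1-oxo-8-(TBDPS-oxy)octan-2-yl]benzoate | COC(=O)c1cc([C@@H](C=O)[C@@H](C)CCC[C@H](C)CO[Si](c2ccccc2)(c2ccccc2)C(C)(C)C)cc(OCc2ccccc2)c1OC | intermediate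
15 | methyl 3-(benzyloxy)-2-methoxy-5-[(3S,4S,8S)-4,8-dimethyl-9-(TBDPS-oxy)non-1-en-3-yl]benzoate | COC(=O)c1cc([C@@H](C=C)[C@@H](C)CCC[C@H](C)CO[Si](c2ccccc2)(c2ccccc2)C(C)(C)C)cc(OCc2ccccc2)c1OC | intermediate
16 | methyl 3-hydroxy-2-methoxy-5-[(3S,4S,8S)-4,8-dimethyl-9-(TBDPS-oxy)non-1-en-3-yl]benzoate | COC(=O)c1cc([C@@H](C=C)[C@@H](C)CCC[C@H](C)CO[Si](c2ccccc2)(c2ccccc2)C(C)(C)C)cc(O)c1OC | intermediate
17 | methyl 3-hydroxy-4-(hydroxymethyl)-2-methoxy-5-[(3S,4S,8S)-4,8-dimethyl-9-(TBDPS-oxy)non-1-en-3-yl]benzoate (as its magnesium phenoxide, not isolated) | COC(=O)c1cc([C@@H](C=C)[C@@H](C)CCC[C@H](C)CO[Si](c2ccccc2)(c2ccccc2)C(C)(C)C)c(CO)c(O)c1OC | intermediate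
18 | methyl 4-formyl-3-hydroxy-2-methoxy-5-[(3S,4S,8S)-4,8-dimethyl-9-(TBDPS-oxy)non-1-en-3-yl]benzoate | COC(=O)c1cc([C@@H](C=C)[C@@H](C)CCC[C@H](C)CO[Si](c2ccccc2)(c2ccccc2)C(C)(C)C)c(C=O)c(O)c1OC | intermediate
19 | methyl (8S)-4-hydroxy-3-methoxy-8-[(2S,6S)-6-methyl-7-(TBDPS-oxy)heptan-2-yl]-5-oxo-5,6,7,8-tetrahydronaphthalene-2-carboxylate | COC(=O)c1cc2c(c(O)c1OC)C(=O)CC[C@H]2[C@@H](C)CCC[C@H](C)CO[Si](c1ccccc1)(c1ccccc1)C(C)(C)C | intermediate
20 | methyl (8S)-3-methoxy-4-(methoxymethoxy)-8-[(2S,6S)-6-methyl-7-(TBDPS-oxy)heptan-2-yl]-5-oxo-5,6,7,8-tetrahydronaphthalene-2-carboxylate | COC(=O)c1cc2c(c(OCOC)c1OC)C(=O)CC[C@H]2[C@@H](C)CCC[C@H](C)CO[Si](c1ccccc1)(c1ccccc1)C(C)(C)C | intermediate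
21 | potassium enolate of 20, C1(O–)=C2 (not isolated) | COC(=O)c1cc2c(c(OCOC)c1OC)C([O-])=CC[C@H]2[C@@H](C)CCC[C@H](C)CO[Si](c1ccccc1)(c1ccccc1)C(C)(C)C.[K+] | intermediate
22 | methyl (8S)-3-methoxy-4-(methoxymethoxy)-8-[(2S,6S)-6-methyl-7-(TBDPS-oxy)heptan-2-yl]-5-(triflyloxy)-7,8-dihydronaphthalene-2-carboxylate | COC(=O)c1cc2c(c(OCOC)c1OC)C(OS(=O)(=O)C(F)(F)F)=CC[C@H]2[C@@H](C)CCC[C@H](C)CO[Si](c1ccccc1)(c1ccccc1)C(C)(C)C | intermediate
23 | methyl (8S)-3-methoxy-4-(methoxymethoxy)-5-methyl-8-[(2S,6S)-6-methyl-7-(TBDPS-oxy)heptan-2-yl]-7,8-dihydronaphthalene-2-carboxylate | COC(=O)c1cc2c(c(OCOC)c1OC)C(C)=CC[C@H]2[C@@H](C)CCC[C@H](C)CO[Si](c1ccccc1)(c1ccccc1)C(C)(C)C | intermediate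
24 | methyl (5R,8S)-3-methoxy-4-(methoxymethoxy)-5-methyl-8-[(2S,6S)-6-methyl-7-(TBDPS-oxy)heptan-2-yl]-5,6,7,8-tetrahydronaphthalene-2-carboxylate | COC(=O)c1cc2c(c(OCOC)c1OC)[C@H](C)CC[C@H]2[C@@H](C)CCC[C@H](C)CO[Si](c1ccccc1)(c1ccccc1)C(C)(C)C | intermediate
25 | methyl (5R,8S)-4-hydroxy-8-[(2S,6S)-7-hydroxy-6-methylheptan-2-yl]-3-methoxy-5-methyl-5,6,7,8-tetrahydronaphthalene-2-carboxylate; (1R,4S,11S,15S) in the locants used here | COC(=O)c1cc2c(c(O)c1OC)[C@H](C)CC[C@H]2[C@@H](C)CCC[C@H](C)CO | target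

## Step count and risks

Total steps: 19 (steps 1–4 aryl branch, steps 5–9 chain branch, steps 10–19 after the union).
Longest linear sequence: 15 steps (steps 5 to 19, from (S)-citronellal).

Steps most likely to fail:

1. Step 14 (ring B closure). The hydride may insert in the branched sense and the acyl group then close exo to the five-membered ketone; the alkene may walk into conjugation with ring A, which erases C4; or the acyl rhodium hydride may lose CO. The fallback sets out from 18 and comes back at 20, and closes ring B by metathesis at C2=C3 instead. Salicylaldehyde 18 is protected (MOMCl, i-Pr2NEt) as the MOM ether F1. Vinylmagnesium bromide at −78 °C adds to the aldehyde and not to the ester to give the divinyl carbinol F2 (either C1 epimer). Ring-closing metathesis with second-generation Grubbs catalyst, RuCl2(=CHPh)(H2IMes)(PCy3), under neutral conditions gives, with loss of ethene, the 1,4-dihydronaphthalen-1-ol F3. This is hydrogenated in the same flask under H2 on the ruthenium residue to the tetralol F4, before it can lose water to a naphthalene. Dess–Martin oxidation of F4 gives ketone 20.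

2. Step 10 (C4–aryl bond). Enamine formation from the β-branched aldehyde may be slower than decay of the iodonium salt, the C11 centre may erode facial control, and C4 may epimerise before methylenation. The fallback sets out from 13 and comes back at 14, and moves the arylation to an imide whose product does not epimerise. Pinnick oxidation (NaClO2, NaH2PO4, 2-methylbut-2-ene) gives the carboxylic acid F5. Coupling with oxazolidin-2-one (DCC, DMAP) gives the N-acyl oxazolidinone F6. NaN(SiMe3)2/Me3SiCl at −78 °C gives the (Z)-trimethylsilyl ketene N,O-acetal F7. This is arylated by 7 under Cu(OTf)2 and the Ph-box ligand antipode that gives (4S) (enol silane α-arylation with diaryliodonium salts) to the α-aryl imide F8. LiBH4/MeOH at 0 °C reduces the imide ahead of the aryl ester to the primary alcohol F9. Dess–Martin oxidation at 0 °C gives 14, which is methylenated at once.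

3. Step 18 (C1 stereocentre). The pseudoaxial C4 chain biases hydrogen delivery to the face that gives the cis isomer and may oppose the catalyst, and the peri MOM ether may slow the alkene. The fallback sets out from 23 and comes back at 24 by a radical route under thermodynamic rather than catalyst control: hydrogen-atom-transfer hydrogenation with Mn(dpm)3, PhSiH3 and t-BuOOH in i-PrOH. In it the C1 benzylic radical should take up hydrogen so that the methyl group goes pseudoaxial, away from the C8 oxygen, which is the trans arrangement with the pseudoaxial C4 chain. The minor isomer would be removed by chromatography after step 19. This fallback makes no new compound, F0.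

## Further compounds

F1 | step 14 | MOM ether of 18: methyl 4-formyl-2-methoxy-3-(methoxymethoxy)-5-[(3S,4S,8S)-4,8-dimethyl-9-(TBDPS-oxy)non-1-en-3-yl]benzoate | COC(=O)c1cc([C@@H](C=C)[C@@H](C)CCC[C@H](C)CO[Si](c2ccccc2)(c2ccccc2)C(C)(C)C)c(C=O)c(OCOC)c1OC
F2 | step 14 | divinyl carbinol: methyl 4-(1-hydroxyprop-2-en-1-yl)-2-methoxy-3-(methoxymethoxy)-5-[(3S,4S,8S)-4,8-dimethyl-9-(TBDPS-oxy)non-1-en-3-yl]benzoate, either C1 epimer | COC(=O)c1cc([C@@H](C=C)[C@@H](C)CCC[C@H](C)CO[Si](c2ccccc2)(c2ccccc2)C(C)(C)C)c(C(O)C=C)c(OCOC)c1OC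
F3 | step 14 | 1,4-dihydronaphthalen-1-ol: ring B with C1–OH and C2=C3, C4 as in 18, C8 OMOM | COC(=O)c1cc2c(c(OCOC)c1OC)C(O)C=C[C@H]2[C@@H](C)CCC[C@H](C)CO[Si](c1ccccc1)(c1ccccc1)C(C)(C)C
F4 | step 14 | tetralol: ring B saturated with C1–OH, C4 as in 18, C8 OMOM | COC(=O)c1cc2c(c(OCOC)c1OC)C(O)CC[C@H]2[C@@H](C)CCC[C@H](C)CO[Si](c1ccccc1)(c1ccccc1)C(C)(C)C
F5 | step 10 | (3S,7S)-3,7-dimethyl-8-(TBDPS-oxy)octanoic acid | OC(=O)C[C@@H](C)CCC[C@H](C)CO[Si](c1ccccc1)(c1ccccc1)C(C)(C)C
F6 | step 10 | 3-[(3S,7S)-3,7-dimethyl-8-(TBDPS-oxy)octanoyl]-1,3-oxazolidin-2-one | O=C(C[C@@H](C)CCC[C@H](C)CO[Si](c1ccccc1)(c1ccccc1)C(C)(C)C)N1CCOC1=O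
F7 | step 10 | (Z)-trimethylsilyl ketene N,O-acetal of F6 | C[Si](C)(C)O/C(=C\[C@@H](C)CCC[C@H](C)CO[Si](c1ccccc1)(c1ccccc1)C(C)(C)C)N1CCOC1=O
F8 | step 10 | α-aryl imide: 3-[(2S,3S,7S)-2-aryl-3,7-dimethyl-8-(TBDPS-oxy)octanoyl]-1,3-oxazolidin-2-one, aryl = 3-(benzyloxy)-4-methoxy-5-(methoxycarbonyl)phenyl | COC(=O)c1cc([C@@H](C(=O)N2CCOC2=O)[C@@H](C)CCC[C@H](C)CO[Si](c2ccccc2)(c2ccccc2)C(C)(C)C)cc(OCc2ccccc2)c1OC
F9 | step 10 | primary alcohol: methyl 3-(benzyloxy)-5-[(2S,3S,7S)-1-hydroxy-3,7-dimethyl-8-(TBDPS-oxy)octan-2-yl]-2-methoxybenzoate | COC(=O)c1cc([C@@H](CO)[C@@H](C)CCC[C@H](C)CO[Si](c2ccccc2)(c2ccccc2)C(C)(C)C)cc(OCc2ccccc2)c1OC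
F0 | step 18 | none | none
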